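**Retrosynthetic overview**
1. The target is fisetinidol-(4α→6)-catechin; the one strategic cut is the interflavanyl bond between C4 of the upper pyran (C) ring and C6 of the lower phloroglucinol (D) ring.
2. That bond is made by a one-pot oxidative arylation of the C3=C4 bond of a (2S)-flav-3-ene: DMDO epoxidation, then Friedel–Crafts opening of the oxirane at C4 by C6 of 8-bromo-tetra-O-benzylcatechin. This installs O3, the C4–C6 bond and the C3/C4 stereocentres from the single C2 stereocentre.
3. Enabling feature: in ring A, O7 is para and O1 ortho to C4a, so C4 is a quinone-methide-type benzylic carbon and the oxirane opens only there; in ring D, C6 lies between O5 and O7, and Br at C8 blocks the competing site.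
4. Flav-3-ene: 7-hydroxychromone (A/C rings bought) → Rh-catalysed asymmetric 1,4-arylation (B ring, C2) → NaBH4 → dehydration. Nucleophile: (+)-catechin (D/F/E rings and two stereocentres bought) → benzylation → C8 bromination.
5. No permanent ring is built: the only ring formed is the transient oxirane (step 7), opened in the same flask; one hydrogenolysis then removes seven benzyl groups and the bromine.

Key step: step 7

Assumption: the facial sense of the Rh/bisphosphine 1,4-arylation in step 2 is taken from the cyclic-enone model, by which the (S)-biaryl ligand places the aryl group on the face that corresponds to (2S) in a chroman-4-one; if the opposite sense is found, the (R)-ligand is used and nothing else changes.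

**Route**

Step 1
Reactants: 1 7-hydroxy-4H-chromen-4-one
Product: 2 7-(benzyloxy)-4H-chromen-4-one
Conditions: BnBr (1.2 equiv), K2CO3, DMF, rt
Reagents that add atoms: benzyl bromide, BrCc1ccccc1
Why: Williamson etherification of the acidic 7-OH (a vinylogous acid) under carbonate conditions that the chromone ring tolerates.

Step 2
Reactants: 2 7-(benzyloxy)-4H-chromen-4-one; 3 [3,4-bis(benzyloxy)phenyl]boronic acid
Product: 4 (2S)-7-(benzyloxy)-2-[3,4-bis(benzyloxy)phenyl]chroman-4-one
Conditions: 3 (2.5 equiv), [Rh(OH)(cod)]2 (2.5 mol%), (S)-MeO-F12-BIPHEP (5.5 mol%), toluene/H2O (20:1), 25 °C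
Reagents that add atoms: none
Why: Hayashi–Miyaura Rh(I)-catalysed asymmetric 1,4-addition of an arylboronic acid to a chromone, a precedented route to flavanones, in which the ligand-bound aryl–Rh inserts the C2=C3 bond from one face and so sets C2 (S), while the neutral conditions suppress retro-oxa-Michael racemisation.

Step 3
Reactants: 4 (2S)-7-(benzyloxy)-2-[3,4-bis(benzyloxy)phenyl]chroman-4-one
Product: 5 (2S,4S)-7-(benzyloxy)-2-[3,4-bis(benzyloxy)phenyl]chroman-4-ol (2,4-cis)
Conditions: NaBH4, THF/MeOH (4:1), 0 °C
Reagents that add atoms: none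
Why: NaBH4 1,2-reduction with axial hydride delivery on the half-chair that carries an equatorial 2-aryl group should give the 2,4-cis alcohol, whose C4 configuration is immaterial because C4 becomes sp2 in step 4.

Step 4
Reactants: 5 (2S,4S)-7-(benzyloxy)-2-[3,4-bis(benzyloxy)phenyl]chroman-4-ol
Product: 6 (2S)-7-(benzyloxy)-2-[3,4-bis(benzyloxy)phenyl]-2H-chromene (tri-O-benzyl flav-3-ene)
Conditions: Martin sulfurane (1.3 equiv), CH2Cl2, 0 °C → rt, exclusion of light
Reagents that add atoms: none
Why: Martin sulfurane dehydration, in which the alkoxysulfonium of the p-alkoxybenzylic C4–OH ionises and loses H3 under non-acidic conditions to give the A-ring-conjugated C3=C4 alkene without touching C2.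

Step 5
Reactants: 7 (+)-catechin
Product: 8 5,7,3',4'-tetra-O-benzyl-(+)-catechin
Conditions: BnBr (4.4 equiv), K2CO3, DMF, 0 °C → rt
Reagents that add atoms: benzyl bromide, BrCc1ccccc1
Why: Williamson etherification in which carbonate deprotonates only the four phenols, so the secondary 3-OH stays free and C2/C3 are untouched.

Step 6
Reactants: 8 5,7,3',4'-tetra-O-benzyl-(+)-catechin
Product: 9 8-bromo-5,7,3',4'-tetra-O-benzyl-(+)-catechin
Conditions: NBS (1.0 equiv), CH2Cl2, −78 °C → rt
Reagents that add atoms: N-bromosuccinimide, O=C1CCC(=O)N1Br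
Why: electrophilic aromatic bromination, which in tetra-O-benzyl flavan-3-ols goes to C8, the most reactive carbon of the phloroglucinol-type ring, and so places the blocking group that leaves C6 as the only free D-ring position.

Step 7
Reactants: 6 (2S)-7-(benzyloxy)-2-[3,4-bis(benzyloxy)phenyl]-2H-chromene; 9 8-bromo-5,7,3',4'-tetra-O-benzyl-(+)-catechin
Product: 11 heptabenzyl 8-bromo-fisetinidol-(4α→6)-catechin, via 2,3-trans-flav-3-ene oxide 10 (not isolated)
Conditions: (i) DMDO (1.05 equiv, acetone-free solution in CH2Cl2), 4 Å MS, CH2Cl2, −40 °C, dark; (ii) 9 (2.5 equiv), then BF3·OEt2 (0.2 equiv), −78 → −40 °C; Et3N quench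
Reagents that add atoms: dimethyldioxirane, CC1(C)OO1
Why: Proposed new method: DMDO should transfer oxygen to the electron-rich styrenic C3=C4 bond of 6 in a concerted spiro transition state on the face anti to the 2-aryl group, closing the only ring made in this step, the transient oxirane of 10 (one-step [2+1] oxygen-atom transfer), and so fixing C3 with O3 trans to the C2 aryl. BF3 then opens the oxirane only at C4, because O7 (para to C4a) and O1 (on C8a, ortho) of ring A stabilise positive charge there as a quinone-methide-type oxocarbenium, and C6 of 9 attacks this carbon anti to the BF3-bound O3, so C4 is set by inversion (3,4-trans, 4α) and the unit becomes 2,3-trans-3,4-trans with all three substituents equatorial. The closest known reactions are DMDO epoxidation of flav-3-enes with in situ trans-opening at C4 by oxygen nucleophiles, Lewis-acid Friedel–Crafts opening of aryl oxiranes by electron-rich arenes and the classical Friedel–Crafts union of C4 flavanyl cations with flavan-3-ols; new is their merger with a carbon nucleophile to forge an interflavanyl C–C bond directly from an alkene. The selectivity the step needs on the nucleophile, C6 over C8 of ring D, is secured by the bromine at C8, which leaves C6 between O5 and O7 as the only free phloroglucinol-type carbon, while O-alkylation by the free 3-OH of 9 is reversible under BF3 and should drain to the C-aryl product. Self-alkylation is disfavoured because the resorcinol-type A ring of 6 and 10 is a far weaker nucleophile than the trioxygenated D ring, and low temperature plus an excess of 9 should outrun the unimolecular 1,2-hydride shift to the flavan-3-one. Since 9 is enantiopure, any product from residual (2R)-6 is a diastereomer of 11 and is removed by chromatography here.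

Step 8
Reactants: 11 heptabenzyl 8-bromo-fisetinidol-(4α→6)-catechin
Product: 12 CNP0141631.1, fisetinidol-(4α→6)-catechin
Conditions: H2 (1 atm), Pd(OH)2/C, Et3N (1.5 equiv), THF/MeOH/H2O, rt; Sephadex LH-20
Reagents that add atoms: none
Why: Pd-catalysed hydrogenolysis should cleave the seven benzyl ethers and the aryl C–Br bond in one operation with Et3N taking up HBr, under conditions in which the ring C2–O1 bonds and the interflavanyl C4–C6 bond of proanthocyanidins are known to survive and no stereocentre is touched.

**Compound list**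
1 | 7-hydroxy-4H-chromen-4-one (7-hydroxychromone) | O=c1ccoc2cc(O)ccc12 | starting material
2 | 7-(benzyloxy)-4H-chromen-4-one | O=c1ccoc2cc(OCc3ccccc3)ccc12 | intermediate
3 | [3,4-bis(benzyloxy)phenyl]boronic acid | OB(O)c1ccc(OCc2ccccc2)c(OCc2ccccc2)c1 | starting material
4 | (2S)-7-(benzyloxy)-2-[3,4-bis(benzyloxy)phenyl]chroman-4-one (tri-O-benzyl-(S)-butin) | O=C1C[C@@H](c2ccc(OCc3ccccc3)c(OCc3ccccc3)c2)Oc2cc(OCc3ccccc3)ccc21 | intermediate
5 | (2S,4S)-7-(benzyloxy)-2-[3,4-bis(benzyloxy)phenyl]chroman-4-ol (2,4-cis) | O[C@H]1C[C@@H](c2ccc(OCc3ccccc3)c(OCc3ccccc3)c2)Oc2cc(OCc3ccccc3)ccc21 | intermediate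
6 | (2S)-7-(benzyloxy)-2-[3,4-bis(benzyloxy)phenyl]-2H-chromene (tri-O-benzyl flav-3-ene) | C1=C[C@@H](c2ccc(OCc3ccccc3)c(OCc3ccccc3)c2)Oc2cc(OCc3ccccc3)ccc21 | intermediate
7 | (+)-catechin, (2R,3S)-2-(3,4-dihydroxyphenyl)chroman-3,5,7-triol | O[C@H]1Cc2c(O)cc(O)cc2O[C@@H]1c1ccc(O)c(O)c1 | starting material
8 | 5,7,3',4'-tetra-O-benzyl-(+)-catechin | O[C@H]1Cc2c(OCc3ccccc3)cc(OCc3ccccc3)cc2O[C@@H]1c1ccc(OCc2ccccc2)c(OCc2ccccc2)c1 | intermediate
9 | 8-bromo-5,7,3',4'-tetra-O-benzyl-(+)-catechin | O[C@H]1Cc2c(OCc3ccccc3)cc(OCc3ccccc3)c(Br)c2O[C@@H]1c1ccc(OCc2ccccc2)c(OCc2ccccc2)c1 | intermediate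
10 | (2R,3S,4S)-7-(benzyloxy)-2-[3,4-bis(benzyloxy)phenyl]-3,4-epoxychroman (flavan numbering; oxirane oxygen trans to the 2-aryl group) | O1[C@@H]2[C@H]1[C@@H](c1ccc(OCc3ccccc3)c(OCc3ccccc3)c1)Oc1cc(OCc3ccccc3)ccc12 | intermediate (not isolated)
11 | (2R,3S,4S)-7-(benzyloxy)-2-[3,4-bis(benzyloxy)phenyl]-4-[(2R,3S)-5,7-bis(benzyloxy)-2-[3,4-bis(benzyloxy)phenyl]-8-bromo-3-hydroxychroman-6-yl]chroman-3-ol (heptabenzyl 8-bromo-fisetinidol-(4α→6)-catechin) | c1ccccc1COc1ccc2c(c1)O[C@H](c1ccc(OCc3ccccc3)c(OCc3ccccc3)c1)[C@@H](O)[C@@H]2c1c(OCc3ccccc3)c(Br)c2c(c1OCc3ccccc3)C[C@H](O)[C@@H](c1ccc(OCc3ccccc3)c(OCc3ccccc3)c1)O2 | intermediate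
12 | CNP0141631.1, fisetinidol-(4α→6)-catechin: (2R,3S,4S)-2-(3,4-dihydroxyphenyl)-4-[(2R,3S)-2-(3,4-dihydroxyphenyl)-3,5,7-trihydroxychroman-6-yl]chroman-3,7-diol | Oc1ccc2c(c1)O[C@H](c1ccc(O)c(O)c1)[C@@H](O)[C@@H]2c1c(O)cc2c(c1O)C[C@H](O)[C@@H](c1ccc(O)c(O)c1)O2 | target

**Step count**
Total: 8 steps. Longest linear sequence: 6 steps (1, 2, 3, 4, 7, 8); the nucleophile branch is 2 steps (5, 6).

**Steps most likely to fail**

Step 7 (Proposed new method). After the oxirane opens, the C4 cation may collapse by a 1,2-hydride shift to the flavan-3-one, or alkylate another A ring, faster than it is captured by the hindered, bromine-deactivated C6 of 9. The fallback uses known chemistry, sets out from 6 and returns at 11. Catalytic OsO4 with NMO in acetone–water should dihydroxylate 6 anti to the 2-aryl group and give the bench-stable (2R,3S,4S)-2,3-trans-3,4-cis-flavan-3,4-diol F1. F1 is then ionised at C4 with TiCl4 in CH2Cl2 (−78 → 0 °C) in the presence of 9 (3 equiv), the classical Friedel–Crafts condensation of a flavan-3,4-diol with a flavan-3-ol. The C4 cation is then regenerated reversibly from a stable precursor, and attack anti to O3 should give 11.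

Step 2. Enantioinduction or insertion may be poor with the donor-substituted chromone and the electron-rich boronic acid, and the ee may erode by reversible retro-oxa-Michael opening of 4. The fallback sets out from 2 and 3 and returns at 5. An achiral Pd(II)/2,2'-bipyridine-catalysed conjugate addition should give the racemic flavanone F2. Kinetic resolution by Noyori-type asymmetric transfer hydrogenation (Rh– or Ru–TsDPEN, HCO2H/Et3N, catalyst antipode for which the (2S)-ketone is the fast substrate) should reduce only the (2S)-enantiomer to 5. The (2R)-flavanone F3 stays as the ketone and is removed by chromatography.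

Step 4. The benzylic cation formed on ionisation may add to the electron-rich alkene of the product (oligomerisation), or C2 may racemise through reversible C2–O1 ionisation or light-induced electrocyclic ring opening of the 2H-chromene. The fallback avoids the flavene altogether, sets out from 4 and returns at 11. Soft enolisation (TMSOTf, Et3N, CH2Cl2, 0 °C) should give the silyl enol ether F4. Rubottom oxidation (DMDO, −40 °C, then acidic work-up) anti to the 2-aryl group should give the (2R,3R)-trans-dihydroflavonol F5. NaBH4 reduction should give the (2R,3S,4R)-2,3-trans-3,4-trans-flavan-3,4-diol F6. TiCl4-mediated condensation of F6 with 9, as described for F1, should give 11.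

**Further compounds**
F1 | step 7 | (2R,3S,4S)-7-(benzyloxy)-2-[3,4-bis(benzyloxy)phenyl]chroman-3,4-diol (2,3-trans-3,4-cis) | O[C@@H]1[C@H](O)[C@@H](c2ccc(OCc3ccccc3)c(OCc3ccccc3)c2)Oc2cc(OCc3ccccc3)ccc21
F2 | step 2 | rac-7-(benzyloxy)-2-[3,4-bis(benzyloxy)phenyl]chroman-4-one | O=C1CC(c2ccc(OCc3ccccc3)c(OCc3ccccc3)c2)Oc2cc(OCc3ccccc3)ccc21
F3 | step 2 | (2R)-7-(benzyloxy)-2-[3,4-bis(benzyloxy)phenyl]chroman-4-one | O=C1C[C@H](c2ccc(OCc3ccccc3)c(OCc3ccccc3)c2)Oc2cc(OCc3ccccc3)ccc21
F4 | step 4 | (2S)-7-(benzyloxy)-2-[3,4-bis(benzyloxy)phenyl]-4-(trimethylsilyloxy)-2H-chromene | C[Si](C)(C)OC1=C[C@@H](c2ccc(OCc3ccccc3)c(OCc3ccccc3)c2)Oc2cc(OCc3ccccc3)ccc21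
F5 | step 4 | (2R,3R)-7-(benzyloxy)-2-[3,4-bis(benzyloxy)phenyl]-3-hydroxychroman-4-one (tri-O-benzyl-(+)-fustin) | O=C1[C@H](O)[C@@H](c2ccc(OCc3ccccc3)c(OCc3ccccc3)c2)Oc2cc(OCc3ccccc3)ccc21
F6 | step 4 | (2R,3S,4R)-7-(benzyloxy)-2-[3,4-bis(benzyloxy)phenyl]chroman-3,4-diol (2,3-trans-3,4-trans) | O[C@H]1[C@H](O)[C@@H](c2ccc(OCc3ccccc3)c(OCc3ccccc3)c2)Oc2cc(OCc3ccccc3)ccc21
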